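**Plan**

- Retrosynthetic cuts, in order: hydroquinone back to quinone and 2,5-dimethoxyarene; C7 carbamate back to C7–OH; the 19-membered ansa lactam at the C3–C4 σ-bond of the (2E,4Z)-dienamide; then C4=C5, N–C1, C6–C7, C8=C9, C10–C11, C11–C12 and C14–C15.
- Forward: the chain grows linearly from the aryl aldehyde (C15) to a vinyl terminus at C5 by three reagent-controlled boron additions, one hydroformylation and one cross-metathesis; the aniline is then acylated with (E)-3-iodo-2-methylacryloyl chloride (C1–C3), and C4 enters with the boron tether.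
- Enabling feature: O7 is homoallylic to C4 (O7–C7–C6–C5=C4), so boron can bridge O7 and C4 in a six-membered 1,2-oxaborinine (O7–B–C4=C5–C6–C7) made by boron-tethered ring-closing metathesis. This small ring forces the 4Z geometry and activates C4.
- Ring order: oxaborinine first, then its Suzuki–Miyaura coupling with the C3 iodide closes the macrocycle, opens the small ring and frees O7–H alone for the carbamate.
- Stereochemistry: C14/C15, C10/C11 and C6/C7 from (Z)-crotyl- and (Z)-γ-methoxyallyl-diisopinocampheylboranes (syn, reagent control); C12 from enamine-catalysed α-benzoyloxylation; 8E from cross-metathesis; 2E from the iodoacrylic acid.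

Key step: step 15

Remark: the ansa chain is numbered C1 (amide carbonyl) to C15 (benzylic carbon); in this numbering the target is 2E,4Z,6S,7S,8E,10S,11R,12S,14S,15R.
Remark: compounds 1, 10, 14 and 19 and all reagents are taken as commercial; the facial sense of the three boron additions and of the organocatalyst is assigned from the accepted transition-state models.

**Route**

Step 1
Reactants: 1 2-hydroxy-5-methoxy-3-nitrobenzaldehyde
Product: 2 2,5-dimethoxy-3-nitrobenzaldehyde
Conditions: MeI, K2CO3, DMF, rt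
Reagents that add atoms: iodomethane, CI
Why: Williamson O-methylation of the acidic ortho-nitrophenol should be clean and gives the methyl ether that later serves as a latent quinone oxygen.

Step 2
Reactants: 2 2,5-dimethoxy-3-nitrobenzaldehyde
Product: 3 (1R,2S)-1-(2,5-dimethoxy-3-nitrophenyl)-2-methylbut-3-en-1-ol
Conditions: (Z)-crotyl-B(Ipc)2 [made from cis-2-butene, n-BuLi, KOt-Bu, then (+)-Ipc2BOMe (isopinocampheyl groups from (−)-α-pinene), then BF3·OEt2], THF/Et2O, −78 °C; then NaOH, H2O2
Reagents that add atoms: (Z)-crotyldiisopinocampheylborane, C/C=C\CB([C@H]1C[C@H]2C[C@@H]([C@@H]1C)C2(C)C)[C@H]3C[C@H]4C[C@@H]([C@@H]3C)C4(C)C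
Why: Brown asymmetric crotylboration through a closed chair transition state: the (Z)-crotyl geometry sets the 14,15-syn relationship and the isopinocampheyl groups direct the new bond to the Re face of the aldehyde, which should give 15R,14S.

Step 3
Reactants: 3 (1R,2S)-1-(2,5-dimethoxy-3-nitrophenyl)-2-methylbut-3-en-1-ol
Product: 4 2,5-dimethoxy-1-[(1R,2S)-1-methoxy-2-methylbut-3-en-1-yl]-3-nitrobenzene
Conditions: NaH, MeI, THF, 0 °C to rt
Reagents that add atoms: iodomethane, CI
Why: Williamson methylation of the secondary benzylic alkoxide installs the C15 methyl ether without touching either stereocentre.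

Step 4
Reactants: 4 2,5-dimethoxy-1-[(1R,2S)-1-methoxy-2-methylbut-3-en-1-yl]-3-nitrobenzene
Product: 5 (4S,5R)-5-(2,5-dimethoxy-3-nitrophenyl)-5-methoxy-4-methylpentanal
Conditions: Rh(acac)(CO)2 (1 mol%), Xantphos, CO/H2 (1:1, 10 bar), toluene, 70 °C
Reagents that add atoms: carbon monoxide, [C-]#[O+]
Why: Rhodium-catalysed linear-selective hydroformylation; the wide-bite-angle diphosphine and the α-branch of the alkene should send the formyl group to the terminal carbon, which adds C11 and no stereocentre.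

Step 5
Reactants: 5 (4S,5R)-5-(2,5-dimethoxy-3-nitrophenyl)-5-methoxy-4-methylpentanal
Product: 6 (2S,4S,5R)-5-(2,5-dimethoxy-3-nitrophenyl)-5-methoxy-4-methyl-1-oxopentan-2-yl benzoate
Conditions: (S)-2-tritylpyrrolidine (10 mol%), (PhCO2)2, hydroquinone (10 mol%), THF, 0 °C
Reagents that add atoms: dibenzoyl peroxide, O=C(OOC(=O)c1ccccc1)c1ccccc1
Why: Enamine-catalysed α-benzoyloxylation of the aldehyde; the trityl group shields one face of the (E)-enamine, so the peroxide oxygen should be delivered to the open face and give 12S under catalyst control.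

Step 6
Reactants: 6 (2S,4S,5R)-5-(2,5-dimethoxy-3-nitrophenyl)-5-methoxy-4-methyl-1-oxopentan-2-yl benzoate
Product: 8 (3S,4R,5S,7S,8R)-8-(2,5-dimethoxy-3-nitrophenyl)-8-methoxy-3,7-dimethyloct-1-ene-4,5-diol, via hydroxy benzoate 7 (not isolated)
Conditions: (Z)-crotyl-B(Ipc)2 [made as in step 2 from cis-2-butene, n-BuLi, KOt-Bu, (+)-Ipc2BOMe, BF3·OEt2], THF/Et2O, −78 °C; then NaOH, H2O2, THF/MeOH, 0 °C to rt
Reagents that add atoms: (Z)-crotyldiisopinocampheylborane, C/C=C\CB([C@H]1C[C@H]2C[C@@H]([C@@H]1C)C2(C)C)[C@H]3C[C@H]4C[C@@H]([C@@H]3C)C4(C)C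
Why: A second Brown crotylboration, matched with the Felkin–Anh/Cornforth preference of the α-acyloxy aldehyde, should set 11R (anti to the C12 oxygen) and 10S (syn to the C11 hydroxyl), and the alkaline hydroperoxide work-up also saponifies the benzoate to the diol.

Step 7
Reactants: 8 (3S,4R,5S,7S,8R)-8-(2,5-dimethoxy-3-nitrophenyl)-8-methoxy-3,7-dimethyloct-1-ene-4,5-diol
Product: 9 (4R,5S)-4-[(2S)-but-3-en-2-yl]-5-[(2S,3R)-3-(2,5-dimethoxy-3-nitrophenyl)-3-methoxy-2-methylpropyl]-2,2-dimethyl-1,3-dioxolane (the cis-acetonide of 8)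
Conditions: Me2C(OMe)2, PPTS, CH2Cl2, rt
Reagents that add atoms: 2,2-dimethoxypropane, COC(C)(C)OC
Why: Acid-catalysed transketalization ties the anti-diol into a cis-dioxolane that is stable to base, boranes, metathesis and palladium.

Step 8
Reactants: 9 the cis-acetonide of 8; 10 methacrolein
Product: 11 (2E,4S)-4-[(4R,5S)-5-[(2S,3R)-3-(2,5-dimethoxy-3-nitrophenyl)-3-methoxy-2-methylpropyl]-2,2-dimethyl-1,3-dioxolan-4-yl]-2-methylpent-2-enal (the C7 enal)
Conditions: second-generation Hoveyda–Grubbs catalyst (5 mol%), 10 (10 equiv), CH2Cl2, 40 °C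
Reagents that add atoms: none
Why: Olefin cross-metathesis of the terminal alkene with the 1,1-disubstituted enal is driven by loss of ethylene, and the trisubstituted enal should form as the thermodynamically favoured E isomer.

Step 9
Reactants: 11 the C7 enal
Product: 12 (3S,4S,5E,7S)-7-[(4R,5S)-5-[(2S,3R)-3-(2,5-dimethoxy-3-nitrophenyl)-3-methoxy-2-methylpropyl]-2,2-dimethyl-1,3-dioxolan-4-yl]-3-methoxy-5-methylocta-1,5-dien-4-ol (nitro alcohol with 6S-OMe, 7S-OH and a vinyl group on C6)
Conditions: (Z)-γ-methoxyallyl-B(Ipc)2 [made from allyl methyl ether, s-BuLi, then (+)-Ipc2BOMe, then BF3·OEt2], THF/Et2O, −78 °C; then NaOH, H2O2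
Reagents that add atoms: [(Z)-3-methoxyallyl]diisopinocampheylborane, CO/C=C\CB([C@H]1C[C@H]2C[C@@H]([C@@H]1C)C2(C)C)[C@H]3C[C@H]4C[C@@H]([C@@H]3C)C4(C)C
Why: Brown γ-alkoxyallylboration: the Z-enol ether geometry sets the 6,7-syn relationship and the isopinocampheyl groups direct addition to the Re face of the enal, which should give 6S,7S and install the vinyl group on C6 (C5 plus a terminal CH2) in the same step.

Step 10
Reactants: 12 nitro alcohol
Product: 13 the corresponding aniline (3-amino-2,5-dimethoxyphenyl in place of the nitroarene, all else as in 12)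
Conditions: Fe, NH4Cl, EtOH/H2O, 70 °C
Reagents that add atoms: none
Why: Béchamp-type iron reduction is chemoselective for the nitro group and should leave the alkenes, the allylic alcohol and the acetonide untouched.

Step 11
Reactants: 14 diethyl methylmalonate
Product: 15 diethyl 2-(diiodomethyl)-2-methylpropanedioate
Conditions: NaH, CHI3, Et2O, reflux
Reagents that add atoms: iodoform, IC(I)I
Why: C-alkylation of the malonate enolate with iodoform installs the diiodomethyl group.

Step 12
Reactants: 15 diethyl 2-(diiodomethyl)-2-methylpropanedioate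
Product: 16 (E)-3-iodo-2-methylprop-2-enoic acid
Conditions: KOH, EtOH/H2O, reflux; then aq. HCl
Reagents that add atoms: potassium hydroxide, [K+].[OH-]
Why: Saponification followed by decarboxylative elimination of iodide should deliver the thermodynamically favoured (E)-β-iodoacrylic acid.

Step 13
Reactants: 13 aniline; 16 (E)-3-iodo-2-methylprop-2-enoic acid
Product: 18 the (E)-3-iodo-2-methylacrylanilide of 13 (C7–OH free), via acid chloride 17 (not isolated)
Conditions: 16, (COCl)2, DMF (cat.), CH2Cl2, 0 °C to rt, evaporation; then 13, pyridine, CH2Cl2, −20 °C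
Reagents that add atoms: none
Why: Acid chloride formation and amide formation; without an acyl-transfer catalyst the aniline nitrogen should react far faster than the hindered secondary C7 hydroxyl, and the E-iodoalkene is not touched.

Step 14
Reactants: 18 iodoacrylanilide; 19 dibutyl vinylboronate
Product: 21 oxaborinine (2-butoxy-5,6-dihydro-2H-1,2-oxaborinine ring spanning O7–B–C4=C5–C6–C7; rest as in 18), via mixed vinylboronate 20 (not isolated)
Conditions: 19 (2 equiv), CH2Cl2, rt; second-generation Grubbs catalyst (10 mol%), 40 °C; volatiles removed, used crude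
Reagents that add atoms: none
Why: Boron-tethered ring-closing metathesis: transesterification places the vinylboronate on O7 and ring closure onto the C6 vinyl group (the only alkene that can give a six-membered ring) should give the oxaborinine with loss of ethylene, the boron-bound carbon of 19 becoming C4 and the endocyclic double bond being necessarily cis.

Step 15
Reactants: 21 oxaborinine
Product: 22 the 19-membered (2E,4Z,8E)-macrolactam with free 7S-OH, 11,12-acetonide and 2,5-dimethoxyarene
Conditions: Pd(PPh3)4 (20 mol%), TlOEt, THF/H2O (3:1), rt, slow addition of 21 (final concentration about 1 mM)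
Reagents that add atoms: none
Why: Zerovalent palladium inserts into the C3–I bond of the (E)-iodoacrylamide, TlOEt and water open the oxaborinine to a (Z)-alkenyl borate that transfers C4 to palladium, and reductive elimination joins C3 to C4. The closest known reaction types are the Suzuki–Miyaura macrocyclization of alkenyl iodide/alkenylboron seco compounds and the cross-coupling of cyclic boronic half esters made by boron-tethered metathesis; the silicon counterpart (metathesis to a cyclic alkenylsiloxane, then intramolecular coupling) is established up to macrolactone size. One ring is closed, the 19-membered ansa lactam, by end-to-end alkenyl–alkenyl coupling through a large palladacycle, while the six-membered oxaborinine is opened in the same event and gives back O7–H. No stereocentre is formed; the 4Z geometry is set in step 14 by the six-membered ring and the 2E geometry in step 12 by the iodoacrylic acid, and both should be carried through because oxidative addition, transmetalation and reductive elimination are stereoretentive. The step needs ring closure to win over oligomerization and protodeboronation: slow addition at high dilution secures the first, the thallium-accelerated transmetalation at room temperature the second, and the cis-dioxolane at C11/C12 with the E-alkene at C8 pre-bend the chain.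

Step 16
Reactants: 22 macrolactam alcohol
Product: 24 the C7 carbamate of 22, via N-trichloroacetyl carbamate 23 (not isolated)
Conditions: Cl3CC(O)NCO, CH2Cl2, 0 °C; then K2CO3, MeOH, rt
Reagents that add atoms: trichloroacetyl isocyanate, O=C=NC(=O)C(Cl)(Cl)Cl
Why: Kočovský carbamoylation: the only free hydroxyl (O7, released in step 15) adds to the isocyanate and methanolysis removes the trichloroacetyl group.

Step 17
Reactants: 24 macrolactam carbamate
Product: 25 the corresponding 2-amido-1,4-benzoquinone (11,12-acetonide retained)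
Conditions: (NH4)2Ce(NO3)6, MeCN/H2O, −10 °C
Reagents that add atoms: water, O
Why: Oxidative demethylation of the 2,5-dimethoxyanilide by tetravalent cerium should give the para-quinone quickly at low temperature, before the carbamate, the dienamide or the acetonide can react.

Step 18
Reactants: 25 quinone acetonide
Product: 26 the quinone with free 11R,12S-diol
Conditions: AcOH/H2O (4:1), 40 °C
Reagents that add atoms: none
Why: Acid-catalysed acetal hydrolysis frees the diol at the quinone stage, where the electron-poor ring no longer assists ionization of the C15 benzylic methyl ether.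

Step 19
Reactants: 26 quinone diol
Product: 27 CNP0523404.1 (the hydroquinone)
Conditions: Na2S2O4, EtOAc/H2O, rt, argon
Reagents that add atoms: none
Why: Dithionite reduction of the quinone to the hydroquinone is fast and selective and should leave every other group untouched; the product is isolated with exclusion of air.

**Compound list**

1 | 2-hydroxy-5-methoxy-3-nitrobenzaldehyde | O=Cc1cc(OC)cc([N+](=O)[O-])c1O | starting material
2 | 2,5-dimethoxy-3-nitrobenzaldehyde | O=Cc1cc(OC)cc([N+](=O)[O-])c1OC | intermediate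
3 | (1R,2S)-1-(2,5-dimethoxy-3-nitrophenyl)-2-methylbut-3-en-1-ol | [O-][N+](=O)c1cc(OC)cc(c1OC)[C@H](O)[C@@H](C)C=C | intermediate
4 | 2,5-dimethoxy-1-[(1R,2S)-1-methoxy-2-methylbut-3-en-1-yl]-3-nitrobenzene | [O-][N+](=O)c1cc(OC)cc(c1OC)[C@H](OC)[C@@H](C)C=C | intermediate
5 | (4S,5R)-5-(2,5-dimethoxy-3-nitrophenyl)-5-methoxy-4-methylpentanal | [O-][N+](=O)c1cc(OC)cc(c1OC)[C@H](OC)[C@@H](C)CCC=O | intermediate
6 | (2S,4S,5R)-5-(2,5-dimethoxy-3-nitrophenyl)-5-methoxy-4-methyl-1-oxopentan-2-yl benzoate | [O-][N+](=O)c1cc(OC)cc(c1OC)[C@H](OC)[C@@H](C)C[C@H](OC(=O)c2ccccc2)C=O | intermediate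
7 | (3S,4R,5S,7S,8R)-8-(2,5-dimethoxy-3-nitrophenyl)-4-hydroxy-8-methoxy-3,7-dimethyloct-1-en-5-yl benzoate | [O-][N+](=O)c1cc(OC)cc(c1OC)[C@H](OC)[C@@H](C)C[C@H](OC(=O)c2ccccc2)[C@H](O)[C@@H](C)C=C | intermediate
8 | (3S,4R,5S,7S,8R)-8-(2,5-dimethoxy-3-nitrophenyl)-8-methoxy-3,7-dimethyloct-1-ene-4,5-diol | [O-][N+](=O)c1cc(OC)cc(c1OC)[C@H](OC)[C@@H](C)C[C@H](O)[C@H](O)[C@@H](C)C=C | intermediate
9 | (4R,5S)-4-[(2S)-but-3-en-2-yl]-5-[(2S,3R)-3-(2,5-dimethoxy-3-nitrophenyl)-3-methoxy-2-methylpropyl]-2,2-dimethyl-1,3-dioxolane | [O-][N+](=O)c1cc(OC)cc(c1OC)[C@H](OC)[C@@H](C)C[C@@H]2OC(C)(C)O[C@@H]2[C@@H](C)C=C | intermediate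
10 | methacrolein | CC(=C)C=O | starting material
11 | C7 enal: (2E,4S)-4-[(4R,5S)-5-[(2S,3R)-3-(2,5-dimethoxy-3-nitrophenyl)-3-methoxy-2-methylpropyl]-2,2-dimethyl-1,3-dioxolan-4-yl]-2-methylpent-2-enal | [O-][N+](=O)c1cc(OC)cc(c1OC)[C@H](OC)[C@@H](C)C[C@@H]2OC(C)(C)O[C@@H]2[C@@H](C)/C=C(\C)C=O | intermediate
12 | nitro alcohol: (3S,4S,5E,7S)-7-[(4R,5S)-5-[(2S,3R)-3-(2,5-dimethoxy-3-nitrophenyl)-3-methoxy-2-methylpropyl]-2,2-dimethyl-1,3-dioxolan-4-yl]-3-methoxy-5-methylocta-1,5-dien-4-ol | [O-][N+](=O)c1cc(OC)cc(c1OC)[C@H](OC)[C@@H](C)C[C@@H]2OC(C)(C)O[C@@H]2[C@@H](C)/C=C(\C)[C@H](O)[C@@H](OC)C=C | intermediate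
13 | aniline: the 3-amino-2,5-dimethoxyphenyl analogue of 12 | Nc1cc(OC)cc(c1OC)[C@H](OC)[C@@H](C)C[C@@H]2OC(C)(C)O[C@@H]2[C@@H](C)/C=C(\C)[C@H](O)[C@@H](OC)C=C | intermediate
14 | diethyl methylmalonate | CCOC(=O)C(C)C(=O)OCC | starting material
15 | diethyl 2-(diiodomethyl)-2-methylpropanedioate | CCOC(=O)C(C)(C(I)I)C(=O)OCC | intermediate
16 | (E)-3-iodo-2-methylprop-2-enoic acid | I/C=C(\C)C(=O)O | intermediate
17 | (E)-3-iodo-2-methylprop-2-enoyl chloride | I/C=C(\C)C(=O)Cl | intermediate
18 | iodoacrylanilide: N-acyl derivative of 13 with 16, C7–OH free | I/C=C(\C)C(=O)Nc1cc(OC)cc(c1OC)[C@H](OC)[C@@H](C)C[C@@H]2OC(C)(C)O[C@@H]2[C@@H](C)/C=C(\C)[C@H](O)[C@@H](OC)C=C | intermediate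
19 | dibutyl vinylboronate | C=CB(OCCCC)OCCCC | starting material
20 | mixed boronate: O7-[butoxy(vinyl)boryl] derivative of 18 | I/C=C(\C)C(=O)Nc1cc(OC)cc(c1OC)[C@H](OC)[C@@H](C)C[C@@H]2OC(C)(C)O[C@@H]2[C@@H](C)/C=C(\C)[C@H](OB(OCCCC)C=C)[C@@H](OC)C=C | intermediate
21 | oxaborinine: 2-butoxy-5,6-dihydro-2H-1,2-oxaborinine ring O7–B–C4=C5–C6–C7 (5S-OMe, 6S-alkenyl), iodoacrylanilide retained | I/C=C(\C)C(=O)Nc1cc(OC)cc(c1OC)[C@H](OC)[C@@H](C)C[C@@H]2OC(C)(C)O[C@@H]2[C@@H](C)/C=C(\C)[C@@H]3OB(OCCCC)C=C[C@@H]3OC | intermediate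
22 | macrolactam alcohol: 19-membered (2E,4Z,8E) lactam, 6S-OMe, 7S-OH, 11,12-acetonide, 15R-OMe, 2,5-dimethoxyarene | CO[C@H]1/C=C\C=C(/C)C(=O)Nc2cc(OC)cc(c2OC)[C@H](OC)[C@@H](C)C[C@@H]3OC(C)(C)O[C@@H]3[C@@H](C)/C=C(\C)[C@@H]1O | intermediate
23 | N-trichloroacetyl carbamate of 22 at O7 | CO[C@H]1/C=C\C=C(/C)C(=O)Nc2cc(OC)cc(c2OC)[C@H](OC)[C@@H](C)C[C@@H]3OC(C)(C)O[C@@H]3[C@@H](C)/C=C(\C)[C@@H]1OC(=O)NC(=O)C(Cl)(Cl)Cl | intermediate
24 | C7 carbamate of 22 | CO[C@H]1/C=C\C=C(/C)C(=O)Nc2cc(OC)cc(c2OC)[C@H](OC)[C@@H](C)C[C@@H]3OC(C)(C)O[C@@H]3[C@@H](C)/C=C(\C)[C@@H]1OC(N)=O | intermediate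
25 | quinone acetonide: 2-amido-1,4-benzoquinone form of 24 | CO[C@H]1/C=C\C=C(/C)C(=O)NC2=CC(=O)C=C(C2=O)[C@H](OC)[C@@H](C)C[C@@H]3OC(C)(C)O[C@@H]3[C@@H](C)/C=C(\C)[C@@H]1OC(N)=O | intermediate
26 | quinone diol: 25 with free 11R,12S-diol | CO[C@H]1/C=C\C=C(/C)C(=O)NC2=CC(=O)C=C(C2=O)[C@H](OC)[C@@H](C)C[C@H](O)[C@H](O)[C@@H](C)/C=C(\C)[C@@H]1OC(N)=O | intermediate
27 | CNP0523404.1, the hydroquinone of 26 | CO[C@H]1/C=C\C=C(/C)C(=O)Nc2cc(O)cc(c2O)[C@H](OC)[C@@H](C)C[C@H](O)[C@H](O)[C@@H](C)/C=C(\C)[C@@H]1OC(N)=O | target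

**Count and risks**

Total step count: 19. Longest linear sequence: 17 (steps 1–10 and 13–19).

Steps most likely to fail:

1. Step 15 (macrocyclization). Intermolecular coupling to oligomers, or protodeboronation of the (Z)-alkenylboron, may outrun ring closure. The fallback closes the ring at the amide instead; it sets out from 12 and comes back at 22. Nitro alcohol 12 would be treated with 19 and the second-generation Grubbs catalyst to give the nitro oxaborinine F1. Intermolecular Suzuki–Miyaura coupling of F1 with acid 16 (Pd(PPh3)4, TlOEt, THF/H2O) would give the (2E,4Z)-dienoic acid F2. Reduction with Fe/NH4Cl would give the amino acid F3. Macrolactamization of F3 (bis(2-oxo-3-oxazolidinyl)phosphinic chloride, i-Pr2NEt, toluene, high dilution, 80 °C) would give 22.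

2. Step 14 (boron tether). The reversible boron tether on the hindered C7 hydroxyl may not hold (incomplete transesterification, hydrolysis by adventitious water), so the two alkenes are not brought together. The fallback uses a covalent silicon tether; it sets out from 18 and comes back at 22. Silylation of 18 with chloro(dimethyl)vinylsilane and imidazole would give the vinylsilyl ether F4. Ring-closing metathesis (second-generation Grubbs catalyst, toluene, 80 °C) would give the cyclic alkenylsiloxane F5. Intramolecular fluoride-promoted silicon-based cross-coupling ([(C3H5)PdCl]2, Bu4NF, THF, rt, slow addition) would give 22; the acetonide and the methyl ethers tolerate fluoride.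

3. Step 8 (cross-metathesis). Metathesis at the α-branched alkene next to the dioxolane may be slow, so catalyst decomposition and self-reaction of methacrolein take over. The fallback uses oxidative cleavage and olefination; it sets out from 9 and comes back at 11. Cleavage of 9 (OsO4 cat., NaIO4, 2,6-lutidine, dioxane/H2O) would give the C9 aldehyde F6. Wittig reaction of F6 with 2-(triphenylphosphoranylidene)propanal (toluene, 80 °C) would give the E-enal 11.

**Further compounds**

F1 | step 15 | nitro oxaborinine (2-butoxy-5,6-dihydro-2H-1,2-oxaborinine on the nitroarene chain of 12) | [O-][N+](=O)c1cc(OC)cc(c1OC)[C@H](OC)[C@@H](C)C[C@@H]2OC(C)(C)O[C@@H]2[C@@H](C)/C=C(\C)[C@@H]3OB(OCCCC)C=C[C@@H]3OC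
F2 | step 15 | (2E,4Z,8E)-dienoic acid seco compound with nitroarene and free 7-OH | [O-][N+](=O)c1cc(OC)cc(c1OC)[C@H](OC)[C@@H](C)C[C@@H]2OC(C)(C)O[C@@H]2[C@@H](C)/C=C(\C)[C@H](O)[C@@H](OC)/C=C\C=C(/C)C(O)=O
F3 | step 15 | amino acid seco compound (aniline form of F2) | Nc1cc(OC)cc(c1OC)[C@H](OC)[C@@H](C)C[C@@H]2OC(C)(C)O[C@@H]2[C@@H](C)/C=C(\C)[C@H](O)[C@@H](OC)/C=C\C=C(/C)C(O)=O
F4 | step 14 | O7-dimethyl(vinyl)silyl ether of 18 | I/C=C(\C)C(=O)Nc1cc(OC)cc(c1OC)[C@H](OC)[C@@H](C)C[C@@H]2OC(C)(C)O[C@@H]2[C@@H](C)/C=C(\C)[C@H](O[Si](C)(C)C=C)[C@@H](OC)C=C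
F5 | step 14 | cyclic alkenylsiloxane (2,2-dimethyl-5,6-dihydro-2H-1,2-oxasiline spanning O7–Si–C4=C5–C6–C7) | I/C=C(\C)C(=O)Nc1cc(OC)cc(c1OC)[C@H](OC)[C@@H](C)C[C@@H]2OC(C)(C)O[C@@H]2[C@@H](C)/C=C(\C)[C@@H]3O[Si](C)(C)C=C[C@@H]3OC
F6 | step 8 | C9 aldehyde (terminal CH2 of 9 replaced by O; same spatial arrangement at C10) | [O-][N+](=O)c1cc(OC)cc(c1OC)[C@H](OC)[C@@H](C)C[C@@H]2OC(C)(C)O[C@@H]2[C@@H](C)C=O
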